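The cyclohexene ring (C1–C6; C1 = sp2 carbon carrying the dienoate arm, C4 = aryl-bearing carbon) is opened at C1–C6 and C5–C6. C6, a CH(CO2H) unit lodged between vinylic C1 and C5, is delivered as the carbene carbon of tert-butyl diazoacetate. One palladium-catalysed operation on an acyclic (Z)-vinyl iodide should forge both bonds, close the ring and set C6. That precursor already holds the C5 malonate, the C3/C4 stereodiad (from a single enamine Michael addition) and the complete protected (R)-danshensu dienoate, attached by olefination of an α-iodoenal. Desilylation, oxidation at C3, global acidolysis and decarboxylation at C5 finish the synthesis.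

Key step: step 10

Remark: ring locants of the target (C1 = ring sp2 carbon bearing the side chain, C2 = ring CH=, C3 = CH–CO2H next to C2, C4 = CH–aryl, C5, C6 = CH–CO2H next to C1) are kept for the open-chain precursors; Ar = 2,2-dimethyl-1,3-benzodioxol-5-yl, PMB = 4-methoxybenzyl, TBS = tert-butyldimethylsilyl, Dan = (2R)-1-tert-butoxy-3-Ar-1-oxopropan-2-yl (the O-linked residue of 13); CIP descriptors at C3, C4 and C6 change along the route only because substituent priorities change, no centre being inverted; all starting materials are assumed to be purchased.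

Step 1
Reactants: 1 3,4-dihydroxybenzaldehyde
Product: 2 2,2-dimethyl-1,3-benzodioxole-5-carbaldehyde
Conditions: 2,2-dimethoxypropane, TsOH·H2O (cat.), toluene, reflux through 4 Å sieves; dilute aqueous acid work-up
Reagents that add atoms: 2,2-dimethoxypropane, COC(C)(C)OC
Why: Acid-catalysed transketalisation (acetonide formation) should close the five-membered ketal on the catechol while methanol is trapped on the sieves, and any aldehyde dimethyl acetal reverts to the aldehyde on aqueous work-up.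

Step 2
Reactants: 2 2,2-dimethyl-1,3-benzodioxole-5-carbaldehyde; 3 bis(4-methoxybenzyl) malonate
Product: 4 bis(4-methoxybenzyl) 2-[(2,2-dimethyl-1,3-benzodioxol-5-yl)methylidene]malonate
Conditions: piperidine (cat.), AcOH (cat.), toluene, reflux with azeotropic removal of water
Reagents that add atoms: none
Why: Knoevenagel condensation of a non-enolisable aromatic aldehyde with the symmetric malonate, driven by removal of water, should give a single alkylidene malonate.

Step 3
Reactants: 4 bis(4-methoxybenzyl) 2-[(2,2-dimethyl-1,3-benzodioxol-5-yl)methylidene]malonate; 5 3-[(tert-butyldimethylsilyl)oxy]propanal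
Product: 6 bis(4-methoxybenzyl) 2-[(1S,2R)-1-Ar-2-formyl-3-(TBS-oxy)propyl]malonate (route locants 3R/4S)
Conditions: (R)-α,α-diphenylprolinol trimethylsilyl ether (20 mol %), CHCl3, 4 °C to rt
Reagents that add atoms: none
Why: In this enamine-mediated asymmetric Michael addition of an aldehyde to an alkylidene malonate, the E-enamine of 5 formed with the (R)-configured catalyst should add through its unshielded face in an acyclic synclinal transition state, which sets C3 (R) and C4 (S) together in the syn relationship that becomes 3,4-trans on the ring.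

Step 4
Reactants: 6 bis(4-methoxybenzyl) 2-[(1S,2R)-1-Ar-2-formyl-3-(TBS-oxy)propyl]malonate; 7 (triphenylphosphoranylidene)acetaldehyde
Product: 8 bis(4-methoxybenzyl) 2-[(1S,2R,3E)-1-Ar-5-oxo-2-(TBS-oxymethyl)pent-3-en-1-yl]malonate
Conditions: toluene, 80 °C
Reagents that add atoms: none
Why: Wittig olefination with the formyl-stabilised ylide should give the E-enal under neutral conditions that leave the C3 stereocentre, the silyl ether and the acidic malonate C–H untouched.

Step 5
Reactants: 8 bis(4-methoxybenzyl) 2-[(1S,2R,3E)-1-Ar-5-oxo-2-(TBS-oxymethyl)pent-3-en-1-yl]malonate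
Product: 9 bis(4-methoxybenzyl) 2-[(1S,2S,3Z)-1-Ar-4-iodo-5-oxo-2-(TBS-oxymethyl)pent-3-en-1-yl]malonate
Conditions: I2, pyridine/CH2Cl2 (1:1), DMAP (cat.), 0 °C to rt, dark
Reagents that add atoms: iodine, II
Why: α-Iodination of the enal by amine conjugate addition, iodination and elimination (a Baylis–Hillman-type sequence) should give only the Z-iodide, because elimination restores the alkene with the formyl group trans to C3, while the weak base leaves the hindered malonate C–H alone.

Step 6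
Reactants: 10 (R)-danshensu
Product: 12 (2R)-3-(2,2-dimethyl-1,3-benzodioxol-5-yl)-2-hydroxypropanoic acid, via dioxolanone bis-acetonide 11 (not isolated)
Conditions: 2,2-dimethoxypropane, TsOH·H2O (cat.), toluene, reflux through 4 Å sieves; then LiOH, THF/H2O, 0 °C; HCl (1 M) to pH 3
Reagents that add atoms: 2,2-dimethoxypropane, COC(C)(C)OC; water (as aqueous LiOH), O
Why: Acid-catalysed ketalisation should convert the catechol into its acetonide and the α-hydroxy acid into a dioxolanone, and saponification of this activated ester then frees acid and hydroxyl without touching the base-stable aryl ketal or the stereocentre.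

Step 7
Reactants: 12 (2R)-3-(2,2-dimethyl-1,3-benzodioxol-5-yl)-2-hydroxypropanoic acid
Product: 13 tert-butyl (2R)-3-(2,2-dimethyl-1,3-benzodioxol-5-yl)-2-hydroxypropanoate
Conditions: tert-butyl 2,2,2-trichloroacetimidate, CH2Cl2/cyclohexane, rt
Reagents that add atoms: tert-butyl 2,2,2-trichloroacetimidate, CC(C)(C)OC(=N)C(Cl)(Cl)Cl
Why: tert-Butyl esterification by O-alkylation of the carboxylic acid with the trichloroacetimidate needs no added acid, so the secondary hydroxyl and the acetonide should stay intact.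

Step 8
Reactants: 13 tert-butyl (2R)-3-(2,2-dimethyl-1,3-benzodioxol-5-yl)-2-hydroxypropanoate; 14 diethylphosphonoacetic acid
Product: 15 tert-butyl (2R)-2-{[2-(diethoxyphosphoryl)acetyl]oxy}-3-(2,2-dimethyl-1,3-benzodioxol-5-yl)propanoate
Conditions: DCC, DMAP (cat.), CH2Cl2, 0 °C to rt
Reagents that add atoms: none
Why: Steglich esterification (carbodiimide activation with DMAP catalysis) should acylate the secondary alcohol without affecting the neighbouring stereocentre.

Step 9
Reactants: 9 bis(4-methoxybenzyl) 2-[(1S,2S,3Z)-1-Ar-4-iodo-5-oxo-2-(TBS-oxymethyl)pent-3-en-1-yl]malonate; 15 tert-butyl (2R)-2-{[2-(diethoxyphosphoryl)acetyl]oxy}-3-(2,2-dimethyl-1,3-benzodioxol-5-yl)propanoate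
Product: 16 Dan (2E,4Z,6S,7S)-7-Ar-4-iodo-8,8-bis(PMB-oxycarbonyl)-6-(TBS-oxymethyl)octa-2,4-dienoate
Conditions: LiCl, iPr2NEt, MeCN, 0 °C to rt
Reagents that add atoms: none
Why: Horner–Wadsworth–Emmons olefination under mild LiCl/amine conditions should give the 2E-alkene and leave the Z-iodide, the C3 stereocentre and the malonate C–H unchanged, the malonate anion having no ring closure open to it because C3 and the new arm are trans on C1=C2.

Step 10
Reactants: 16 Dan (2E,4Z,6S,7S)-7-Ar-4-iodo-8,8-bis(PMB-oxycarbonyl)-6-(TBS-oxymethyl)octa-2,4-dienoate; 17 tert-butyl diazoacetate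
Product: 18 2-tert-butyl 1,1-bis(PMB) (2S,5R,6R)-6-Ar-3-[(E)-2-(Dan-oxycarbonyl)ethenyl]-5-(TBS-oxymethyl)cyclohex-3-ene-1,1,2-tricarboxylate (route locants 3R/4R/6S)
Conditions: Pd2(dba)3 (5 mol %), tri(2-furyl)phosphine (20 mol %), Cs2CO3 (2.5 equiv), MeCN/THF (0.02 M), 60 °C, 17 (2.5 equiv) added by syringe pump over 6 h
Reagents that add atoms: none
Why: Proposed new method: zerovalent palladium should insert into the C1–I bond of 16, decompose 17 to a palladium carbene and, by migration of the vinyl carbon C1 onto the carbene carbon, create the C1–C6 bond and an η3-allyl complex over C6–C1–C2, which the caesium enolate of the C5 malonate then alkylates at C6 (C5–C6 bond); the closest known reaction type is the palladium-catalysed three-component coupling of vinyl iodides, diazo esters and amine or malonate nucleophiles via η3-allyl intermediates, which has not been used to close a six-membered ring through the carbene carbon. The ring closes in a formal [5+1] mode, an intramolecular allylic alkylation at the ester-bearing allyl terminus that takes all three allyl carbons into the cyclohexene, the alternative attack at C2 being excluded because it would give a cyclobutane. The Z geometry of the iodide places palladium, and hence C6, cis to C3 on C1=C2, as the endocyclic alkene demands, so ring closure only has to outrun syn/anti isomerisation of the allyl complex. C6 is set by attack of the malonate anti to palladium through a chair-like transition state with the C3 and C4 substituents equatorial and the C6 ester pseudoaxial, where it avoids allylic strain with the C1 arm and ends up trans to the aryl group; this isomer should also be the thermodynamic one if C6 equilibrates under the carbonate base. The step needs carbene insertion to beat direct C5–C1 vinylation, β-hydride loss from C3 and carbene dimerisation, which the weakly donating tri(2-furyl)phosphine, high dilution and slow addition of 17 are meant to secure.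

Step 11
Reactants: 18 2-tert-butyl 1,1-bis(PMB) (2S,5R,6R)-6-Ar-3-[(E)-2-(Dan-oxycarbonyl)ethenyl]-5-(TBS-oxymethyl)cyclohex-3-ene-1,1,2-tricarboxylate
Product: 19 2-tert-butyl 1,1-bis(PMB) (2S,5R,6R)-6-Ar-3-[(E)-2-(Dan-oxycarbonyl)ethenyl]-5-(hydroxymethyl)cyclohex-3-ene-1,1,2-tricarboxylate
Conditions: HF·pyridine, pyridine/THF, 0 °C to rt
Reagents that add atoms: none
Why: Fluoride-mediated desilylation under buffered, non-basic conditions should free the primary alcohol without forming an alkoxide that could lactonise onto a C5 ester, and leaves acetonides and esters intact.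

Step 12
Reactants: 19 2-tert-butyl 1,1-bis(PMB) (2S,5R,6R)-6-Ar-3-[(E)-2-(Dan-oxycarbonyl)ethenyl]-5-(hydroxymethyl)cyclohex-3-ene-1,1,2-tricarboxylate
Product: 21 (1R,4S,6R)-6-Ar-4-(tert-butoxycarbonyl)-3-[(E)-2-(Dan-oxycarbonyl)ethenyl]-5,5-bis(PMB-oxycarbonyl)cyclohex-2-ene-1-carboxylic acid, via C3 aldehyde 20 (not isolated)
Conditions: TEMPO (20 mol %), PhI(OAc)2 (2.5 equiv), MeCN/H2O, rt
Reagents that add atoms: water, O
Why: Oxoammonium-catalysed oxidation (TEMPO with PhI(OAc)2 in aqueous acetonitrile) should take the primary alcohol through the aldehyde hydrate to the acid at near-neutral pH, so C3 should not epimerise and the acid-labile groups survive.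

Step 13
Reactants: 21 (1R,4S,6R)-6-Ar-4-(tert-butoxycarbonyl)-3-[(E)-2-(Dan-oxycarbonyl)ethenyl]-5,5-bis(PMB-oxycarbonyl)cyclohex-2-ene-1-carboxylic acid
Product: 23 (1R,2R,3S,4R)-6-[(1E)-3-{[(1R)-1-carboxy-2-(3,4-dihydroxyphenyl)ethyl]oxy}-3-oxoprop-1-en-1-yl]-3-(3,4-dihydroxyphenyl)cyclohex-5-ene-1,2,4-tricarboxylic acid (target; route locants 3R/4S/5R/6R), via pentacarboxylic acid 22 (not isolated)
Conditions: TFA/H2O/anisole (90:5:5), 0 °C to rt; evaporate; then degassed 1,4-dioxane/H2O, 95 °C, argon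
Reagents that add atoms: none
Why: Acidolysis should remove the tert-butyl and 4-methoxybenzyl esters (cations trapped by anisole) and hydrolyse both acetonides, and thermal decarboxylation of the resulting C5 malonic acid should deliver the proton to the enediol on the face anti to the pseudoaxial C6 carboxyl, which leaves the C5 carboxyl equatorial, trans to the aryl group and cis to the C6 carboxyl (5R).

Compound list

1 | 3,4-dihydroxybenzaldehyde | O=Cc1ccc(O)c(O)c1 | starting material
2 | 2,2-dimethyl-1,3-benzodioxole-5-carbaldehyde | O=Cc1ccc2c(c1)OC(C)(C)O2 | intermediate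
3 | bis(4-methoxybenzyl) malonate | COc1ccc(COC(=O)CC(=O)OCc2ccc(OC)cc2)cc1 | starting material
4 | bis(4-methoxybenzyl) 2-[(2,2-dimethyl-1,3-benzodioxol-5-yl)methylidene]malonate | COc1ccc(COC(=O)C(=Cc2ccc3c(c2)OC(C)(C)O3)C(=O)OCc2ccc(OC)cc2)cc1 | intermediate
5 | 3-[(tert-butyldimethylsilyl)oxy]propanal | O=CCCO[Si](C)(C)C(C)(C)C | starting material
6 | bis(4-methoxybenzyl) 2-[(1S,2R)-1-Ar-2-formyl-3-(TBS-oxy)propyl]malonate | O=C[C@@H](CO[Si](C)(C)C(C)(C)C)[C@H](c1ccc2c(c1)OC(C)(C)O2)C(C(=O)OCc1ccc(OC)cc1)C(=O)OCc1ccc(OC)cc1 | intermediate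
7 | (triphenylphosphoranylidene)acetaldehyde | O=CC=P(c1ccccc1)(c1ccccc1)c1ccccc1 | starting material
8 | bis(4-methoxybenzyl) 2-[(1S,2R,3E)-1-Ar-5-oxo-2-(TBS-oxymethyl)pent-3-en-1-yl]malonate | O=C/C=C/[C@@H](CO[Si](C)(C)C(C)(C)C)[C@H](c1ccc2c(c1)OC(C)(C)O2)C(C(=O)OCc1ccc(OC)cc1)C(=O)OCc1ccc(OC)cc1 | intermediate
9 | bis(4-methoxybenzyl) 2-[(1S,2S,3Z)-1-Ar-4-iodo-5-oxo-2-(TBS-oxymethyl)pent-3-en-1-yl]malonate | O=C/C(I)=C/[C@@H](CO[Si](C)(C)C(C)(C)C)[C@H](c1ccc2c(c1)OC(C)(C)O2)C(C(=O)OCc1ccc(OC)cc1)C(=O)OCc1ccc(OC)cc1 | intermediate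
10 | (R)-danshensu, (2R)-3-(3,4-dihydroxyphenyl)-2-hydroxypropanoic acid | O[C@H](Cc1ccc(O)c(O)c1)C(=O)O | starting material
11 | dioxolanone bis-acetonide, (5R)-5-[(2,2-dimethyl-1,3-benzodioxol-5-yl)methyl]-2,2-dimethyl-1,3-dioxolan-4-one | CC1(C)O[C@H](Cc2ccc3c(c2)OC(C)(C)O3)C(=O)O1 | intermediate
12 | (2R)-3-(2,2-dimethyl-1,3-benzodioxol-5-yl)-2-hydroxypropanoic acid | O[C@H](Cc1ccc2c(c1)OC(C)(C)O2)C(=O)O | intermediate
13 | tert-butyl (2R)-3-(2,2-dimethyl-1,3-benzodioxol-5-yl)-2-hydroxypropanoate | O[C@H](Cc1ccc2c(c1)OC(C)(C)O2)C(=O)OC(C)(C)C | intermediate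
14 | diethylphosphonoacetic acid | CCOP(=O)(CC(=O)O)OCC | starting material
15 | tert-butyl (2R)-2-{[2-(diethoxyphosphoryl)acetyl]oxy}-3-(2,2-dimethyl-1,3-benzodioxol-5-yl)propanoate | CCOP(=O)(CC(=O)O[C@H](Cc1ccc2c(c1)OC(C)(C)O2)C(=O)OC(C)(C)C)OCC | intermediate
16 | Dan (2E,4Z,6S,7S)-7-Ar-4-iodo-8,8-bis(PMB-oxycarbonyl)-6-(TBS-oxymethyl)octa-2,4-dienoate | O=C(/C=C/C(I)=C/[C@@H](CO[Si](C)(C)C(C)(C)C)[C@H](c1ccc2c(c1)OC(C)(C)O2)C(C(=O)OCc1ccc(OC)cc1)C(=O)OCc1ccc(OC)cc1)O[C@H](Cc1ccc2c(c1)OC(C)(C)O2)C(=O)OC(C)(C)C | intermediate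
17 | tert-butyl diazoacetate | CC(C)(C)OC(=O)C=[N+]=[N-] | starting material
18 | 2-tert-butyl 1,1-bis(PMB) (2S,5R,6R)-6-Ar-3-[(E)-2-(Dan-oxycarbonyl)ethenyl]-5-(TBS-oxymethyl)cyclohex-3-ene-1,1,2-tricarboxylate | O=C(/C=C/C1=C[C@@H](CO[Si](C)(C)C(C)(C)C)[C@H](c2ccc3c(c2)OC(C)(C)O3)C(C(=O)OCc2ccc(OC)cc2)(C(=O)OCc2ccc(OC)cc2)[C@H]1C(=O)OC(C)(C)C)O[C@H](Cc1ccc2c(c1)OC(C)(C)O2)C(=O)OC(C)(C)C | intermediate
19 | 2-tert-butyl 1,1-bis(PMB) (2S,5R,6R)-6-Ar-3-[(E)-2-(Dan-oxycarbonyl)ethenyl]-5-(hydroxymethyl)cyclohex-3-ene-1,1,2-tricarboxylate | O=C(/C=C/C1=C[C@@H](CO)[C@H](c2ccc3c(c2)OC(C)(C)O3)C(C(=O)OCc2ccc(OC)cc2)(C(=O)OCc2ccc(OC)cc2)[C@H]1C(=O)OC(C)(C)C)O[C@H](Cc1ccc2c(c1)OC(C)(C)O2)C(=O)OC(C)(C)C | intermediate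
20 | C3 aldehyde, 2-tert-butyl 1,1-bis(PMB) (2S,5R,6R)-6-Ar-3-[(E)-2-(Dan-oxycarbonyl)ethenyl]-5-formylcyclohex-3-ene-1,1,2-tricarboxylate | O=C(/C=C/C1=C[C@@H](C=O)[C@H](c2ccc3c(c2)OC(C)(C)O3)C(C(=O)OCc2ccc(OC)cc2)(C(=O)OCc2ccc(OC)cc2)[C@H]1C(=O)OC(C)(C)C)O[C@H](Cc1ccc2c(c1)OC(C)(C)O2)C(=O)OC(C)(C)C | intermediate
21 | (1R,4S,6R)-6-Ar-4-(tert-butoxycarbonyl)-3-[(E)-2-(Dan-oxycarbonyl)ethenyl]-5,5-bis(PMB-oxycarbonyl)cyclohex-2-ene-1-carboxylic acid | O=C(/C=C/C1=C[C@@H](C(=O)O)[C@H](c2ccc3c(c2)OC(C)(C)O3)C(C(=O)OCc2ccc(OC)cc2)(C(=O)OCc2ccc(OC)cc2)[C@H]1C(=O)OC(C)(C)C)O[C@H](Cc1ccc2c(c1)OC(C)(C)O2)C(=O)OC(C)(C)C | intermediate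
22 | pentacarboxylic acid, (2S,5R,6R)-3-[(1E)-3-{[(1R)-1-carboxy-2-(3,4-dihydroxyphenyl)ethyl]oxy}-3-oxoprop-1-en-1-yl]-6-(3,4-dihydroxyphenyl)cyclohex-3-ene-1,1,2,5-tetracarboxylic acid | O=C(/C=C/C1=C[C@@H](C(=O)O)[C@H](c2ccc(O)c(O)c2)C(C(=O)O)(C(=O)O)[C@H]1C(=O)O)O[C@H](Cc1ccc(O)c(O)c1)C(=O)O | intermediate
23 | (1R,2R,3S,4R)-6-[(1E)-3-{[(1R)-1-carboxy-2-(3,4-dihydroxyphenyl)ethyl]oxy}-3-oxoprop-1-en-1-yl]-3-(3,4-dihydroxyphenyl)cyclohex-5-ene-1,2,4-tricarboxylic acid | O=C(/C=C/C1=C[C@@H](C(=O)O)[C@H](c2ccc(O)c(O)c2)[C@@H](C(=O)O)[C@H]1C(=O)O)O[C@H](Cc1ccc(O)c(O)c1)C(=O)O | target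

Total step count: 13 (10 in the main line, 3 in the danshensu branch). Longest linear sequence: 10 steps (steps 1–5 and 9–13, from 3,4-dihydroxybenzaldehyde).

Steps most likely to fail

1. Step 10 (proposed method). Carbene insertion may lose to direct malonate vinylation at C1 (five-membered ring closure), to syn/anti isomerisation of the allyl complex followed by β-hydride loss from C3, or to carbene dimerisation, and facial control at C6 may be incomplete. The fallback uses known chemistry, sets out from 16 and returns to the route at 18. Nozaki–Hiyama–Kishi addition of the vinyl iodide to tert-butyl glyoxylate (O=CC(=O)OC(C)(C)C; CrCl2, NiCl2 cat., DMSO/THF, rt) should form the C1–C6 bond and give the open-chain C6 hydroxy ester F1 as a pair of C6 epimers. Mesylation (MsCl, Et3N, CH2Cl2, −20 °C) gives the open-chain C6 mesylate F2. Cs2CO3 in MeCN should then close the ring by intramolecular 6-exo-tet alkylation of the malonate at C6 (C5–C6 bond), the C6 epimers converging on 18 by base-mediated equilibration of the ester-bearing centre.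

2. Step 3. Conjugate addition to the electron-rich arylidene malonate may be sluggish, and the syn relationship may erode through reversible enamine formation at C3. The fallback sets out from 2 (with 3 and 7) and comes back at 6, forming C4–C5 instead of C3–C4. Wittig reaction of 2 with 7 (toluene, 80 °C) gives the protected caffeic aldehyde F3. Iminium-catalysed Michael addition of 3 with (R)-α,α-bis[3,5-bis(trifluoromethyl)phenyl]prolinol trimethylsilyl ether (EtOH, 0 °C) should give the (4S)-configured malonate aldehyde F4. Enamine α-hydroxymethylation with aqueous formaldehyde and (S)-α,α-diphenylprolinol trimethylsilyl ether (pH 7 buffer, toluene) then sets C3 in the hydroxymethyl aldehyde F5; the catalyst of opposite configuration is needed here to obtain the syn isomer. Silylation (TBSCl, imidazole, CH2Cl2, −20 °C) returns 6.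

3. Step 13. The liberated catechols may capture 4-methoxybenzyl cations, the unprotected polyacid may degrade or form an anhydride at the temperature needed for decarboxylation, and protonation at C5 may be non-selective. The fallback sets out from 21 and comes back at 23, decarboxylating before the phenols are unmasked. Chemoselective acidolysis of only the two 4-methoxybenzyl esters (5 % TFA, anisole, CH2Cl2, 0 °C) should give the protected C5 malonic acid F6 with tert-butyl esters and acetonides intact. Heating F6 in toluene at 90 °C, with the bulky C6 tert-butyl ester shielding one face and excluding anhydride formation, should give the protected C5 monoacid F7. TFA/H2O at room temperature then removes the remaining groups without heating the free polyphenol.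

Further compounds

F1 | step 10 | open-chain C6 hydroxy ester, Dan (2E,4Z,6R,7S)-7-Ar-4-(2-tert-butoxy-1-hydroxy-2-oxoethyl)-8,8-bis(PMB-oxycarbonyl)-6-(TBS-oxymethyl)octa-2,4-dienoate (both C6 epimers) | O=C(/C=C/C(=C/[C@@H](CO[Si](C)(C)C(C)(C)C)[C@H](c1ccc2c(c1)OC(C)(C)O2)C(C(=O)OCc1ccc(OC)cc1)C(=O)OCc1ccc(OC)cc1)C(O)C(=O)OC(C)(C)C)O[C@H](Cc1ccc2c(c1)OC(C)(C)O2)C(=O)OC(C)(C)C
F2 | step 10 | open-chain C6 mesylate, Dan (2E,4Z,6R,7S)-7-Ar-4-[2-tert-butoxy-1-(methanesulfonyloxy)-2-oxoethyl]-8,8-bis(PMB-oxycarbonyl)-6-(TBS-oxymethyl)octa-2,4-dienoate (both C6 epimers) | O=C(/C=C/C(=C/[C@@H](CO[Si](C)(C)C(C)(C)C)[C@H](c1ccc2c(c1)OC(C)(C)O2)C(C(=O)OCc1ccc(OC)cc1)C(=O)OCc1ccc(OC)cc1)C(OS(C)(=O)=O)C(=O)OC(C)(C)C)O[C@H](Cc1ccc2c(c1)OC(C)(C)O2)C(=O)OC(C)(C)C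
F3 | step 3 | protected caffeic aldehyde, (2E)-3-(2,2-dimethyl-1,3-benzodioxol-5-yl)prop-2-enal | O=C/C=C/c1ccc2c(c1)OC(C)(C)O2
F4 | step 3 | bis(4-methoxybenzyl) 2-[(1S)-1-Ar-3-oxopropyl]malonate | O=CC[C@H](c1ccc2c(c1)OC(C)(C)O2)C(C(=O)OCc1ccc(OC)cc1)C(=O)OCc1ccc(OC)cc1
F5 | step 3 | bis(4-methoxybenzyl) 2-[(1S,2R)-1-Ar-2-formyl-3-hydroxypropyl]malonate | O=C[C@@H](CO)[C@H](c1ccc2c(c1)OC(C)(C)O2)C(C(=O)OCc1ccc(OC)cc1)C(=O)OCc1ccc(OC)cc1
F6 | step 13 | protected C5 malonic acid, (2S,5R,6R)-6-Ar-2-(tert-butoxycarbonyl)-3-[(E)-2-(Dan-oxycarbonyl)ethenyl]cyclohex-3-ene-1,1,5-tricarboxylic acid | O=C(/C=C/C1=C[C@@H](C(=O)O)[C@H](c2ccc3c(c2)OC(C)(C)O3)C(C(=O)O)(C(=O)O)[C@H]1C(=O)OC(C)(C)C)O[C@H](Cc1ccc2c(c1)OC(C)(C)O2)C(=O)OC(C)(C)C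
F7 | step 13 | protected C5 monoacid (route locants 3R/4S/5R/6R), 23 carrying the C6 tert-butyl ester, the danshensu tert-butyl ester and both acetonides | O=C(/C=C/C1=C[C@@H](C(=O)O)[C@H](c2ccc3c(c2)OC(C)(C)O3)[C@@H](C(=O)O)[C@H]1C(=O)OC(C)(C)C)O[C@H](Cc1ccc2c(c1)OC(C)(C)O2)C(=O)OC(C)(C)C
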